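**Direct plan and its weak points**

A direct plan would build dienyl bromide A1 by a six-operation Julia–Kocienski sequence and use it to γ-alkylate a diketone dianion, giving dienyl diketone A2.
The dianion of A2 would open the epoxide of glycidic ester A3 to hydroxy ester A4.
Silylation, Dieckmann closure of C1–C2 to the silyl-protected triketone A5, and desilylation would finish.
Weak point 1, the preparation of A1: thioether formation, sulfur oxidation, silylation, olefination, desilylation and bromination would be a long linear run-up of protecting-group and redox changes that creates one C=C bond.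
Weak point 2, the epoxide opening by the diketone dianion: it would rest on an unproven preference for the epoxide CH2 over the ester carbonyl of A3, with the whole chain already invested.
Weak point 3, the silylation/Dieckmann/desilylation triad: two protecting-group steps would frame a strong-base closure on an ester whose α-carbon is the only stereocenter (epimerisation risk at C6), and fluoride would come last on the triketone–diene.

**Retrosynthetic overview of the new route**

Ring atoms C1, C6, C5, C4, C3 and the C6 oxygen of the 4-hydroxy-2-acylcyclohexane-1,3-dione are the skeleton of (R)-2-hydroxyglutaric acid, bought as its γ-lactone 7. In 7 the C6–O–C3 ester bond, absent from the target, masks the C6 hydroxyl and stores C3 as an acyl donor.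
Key disconnection C2–C3: an O-to-C acyl shift of diketo lactone 13 through a 7-oxabicyclo[2.2.1]heptane hemiketal, whose fragmentation closes the only carbocycle in the last step, frees C6–OH and is a pure isomerisation.
13 comes from ynone 11 by formal hydration (C1'–O); 11 from acid 7 and dienyne 6 by Pd-catalysed acylation (C1–C2); 6 from two simple alkynes by hydrozirconation and alkenyl–alkenyl coupling (C8'–C9').
The design uses no protecting group and no redox adjustment, has no epoxide/ester competition, and takes C6 from the chiral pool without ever breaking its C–O or C–H bond.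

Key step: step 5

Remark on the chemistry: the β-triketone is written as the enol tautomer of the given SMILES; its enol forms interconvert freely, so the same compound is meant whichever is drawn.

**Route**

Step 1
Reactants: 1 nona-1,8-diyne
Product: 3 (E)-1-iodonon-1-en-8-yne, via alkenylzirconocene chloride 2 (not isolated)
Conditions: Cp2Zr(H)Cl (1.0 equiv), 1 (3 equiv), CH2Cl2, rt; then I2, 0 °C
Reagents that add atoms: iodine, II
Why: Hydrozirconation adds Zr–H syn across one terminal alkyne of the symmetric diyne (used in excess to suppress double addition) with Zr at the terminal carbon, and iodinolysis of the C–Zr bond with retention should fix the E-vinyl iodide while the second alkyne stays free.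

Step 2
Reactants: 4 dec-1-yne; 3 (E)-1-iodonon-1-en-8-yne
Product: 6 (8E,10E)-nonadeca-8,10-dien-1-yne, via decenylzirconocene chloride 5 (not isolated)
Conditions: 4 (1.2 equiv), Cp2Zr(H)Cl (1.1 equiv), THF, rt; then 3 (1.0 equiv), Pd(PPh3)4 (5 mol %), ZnCl2 (0.2 equiv), THF, rt
Reagents that add atoms: none
Why: Negishi-type Pd-catalysed alkenyl–alkenyl cross-coupling of an (E)-alkenylzirconocene with an (E)-alkenyl iodide proceeds with retention at both partners, so both diene bonds should be E, and the base-free conditions should leave the terminal alkyne of 3 untouched.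

Step 3
Reactants: 6 (8E,10E)-nonadeca-8,10-dien-1-yne; 7 (2R)-5-oxooxolane-2-carboxylic acid [(R)-5-oxotetrahydrofuran-2-carboxylic acid]
Product: 11 (5R)-5-[(9E,11E)-icosa-9,11-dien-2-ynoyl]oxolan-2-one, via lithium acetylide 8 (not isolated), via alkynylzinc chloride 9 (not isolated), via acid chloride 10 (not isolated)
Conditions: 6, n-BuLi (1.0 equiv), THF, −78 °C; ZnCl2 (1.1 equiv), −78 → 0 °C; then crude 10 [from 7, (COCl)2, DMF (cat.), CH2Cl2, 0 °C → rt, evaporated], Pd(PPh3)4 (3 mol %), THF, 0 °C → rt
Reagents that add atoms: none
Why: Negishi acylation (Pd-catalysed coupling of an alkynylzinc chloride with an acyl chloride) forms C1–C2 under neutral conditions, in which the organozinc should not add to the lactone and no base is present to enolise the α-acyloxy stereocenter C6 or turn 10 into a ketene.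

Step 4
Reactants: 11 (5R)-5-[(9E,11E)-icosa-9,11-dien-2-ynoyl]oxolan-2-one
Product: 13 (5R)-5-[(9E,11E)-3-oxoicosa-9,11-dienoyl]oxolan-2-one, via morpholine enaminone 12 (not isolated)
Conditions: morpholine (1.05 equiv), THF, 0 °C; then 1 M aq. HCl, THF, rt
Reagents that add atoms: water, O
Why: Conjugate addition of a secondary amine to an ynone gives the β-enaminone with nitrogen at C1' only, and mild acid hydrolysis of this vinylogous amide should deliver the 1,3-diketone (a formal regiospecific hydration), while the weakly basic amine and the dilute acid should spare C6–H, the lactone and the diene.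

Step 5
Reactants: 13 (5R)-5-[(9E,11E)-3-oxoicosa-9,11-dienoyl]oxolan-2-one
Product: 17 (6R)-3,6-dihydroxy-2-[(7E,9E)-octadeca-7,9-dienoyl]cyclohex-2-en-1-one (CNP0169831.1), via potassium diketonate 14 (not isolated), via oxabicyclic alkoxide 15 (not isolated), via potassium triketonate 16 (not isolated)
Conditions: KOtBu (1.05 equiv), THF (0.02 M), 0 → 40 °C; then 1 M HCl to pH 2–3
Reagents that add atoms: none
Why: Proposed new method: the single equivalent of KOtBu removes a C2–H (the only doubly activated carbon acid) and potassium diketonate 14 attacks through C2 the lactone carbonyl C3, which the lactone holds in a 1,3-relationship to C6, so that the 7-oxabicyclo[2.2.1]heptan-1-olate 15 forms and at once fragments by cleavage of the C3–O bridge, the bond that is not in the target, after which the liberated C6 alkoxide is quenched by the strongly acidic C2–H of the new triketone to give triketonate 16. The closest known reaction types are the Dieckmann condensation of 1,3-diketone enolates with esters and the base-induced O-to-C acyl shift of enol lactones (ylidenebutenolides) to 2-acylcycloalkane-1,3-diones, neither of which has been shown for a saturated γ-lactone that must pass through a bridged hemiketal. The six-membered carbocycle closes by a 6-exo-trig attack of C2 on C3 through a boat-like, norbornane-type transition state, and the oxygen bridge closes and reopens in the same event. No stereocenter is formed (C2 ends trigonal and the bridgehead centres of 15 are lost), and C6 should keep its R configuration because neither its C–O nor its C–H bond is touched while the base resides on C2 throughout. The step needs C- over O-acylation and ring closure over intermolecular Claisen condensation: O-acylation is reversible and only C-acylation ends in the triketonate, estimated to lie four to five pKa units below the diketonate and formed with relief of the γ-lactone strain, and high dilution favours the intramolecular path.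

**Compound list**

1 | nona-1,8-diyne | C#CCCCCCC#C | starting material
2 | chloridobis(cyclopentadienyl)[(1E)-non-1-en-8-yn-1-yl]zirconium | C#CCCCCC/C=C/[Zr](Cl)(C1C=CC=C1)C1C=CC=C1 | intermediate
3 | (E)-1-iodonon-1-en-8-yne | C#CCCCCC/C=C/I | intermediate
4 | dec-1-yne | CCCCCCCCC#C | starting material
5 | chloridobis(cyclopentadienyl)[(1E)-dec-1-en-1-yl]zirconium | CCCCCCCC/C=C/[Zr](Cl)(C1C=CC=C1)C1C=CC=C1 | intermediate
6 | (8E,10E)-nonadeca-8,10-dien-1-yne | CCCCCCCC/C=C/C=C/CCCCCC#C | intermediate
7 | (2R)-5-oxooxolane-2-carboxylic acid | OC(=O)[C@H]1CCC(=O)O1 | starting material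
8 | lithium (8E,10E)-nonadeca-8,10-dien-1-yn-1-ide | [Li+].CCCCCCCC/C=C/C=C/CCCCCC#[C-] | intermediate
9 | chlorido[(8E,10E)-nonadeca-8,10-dien-1-yn-1-yl]zinc | CCCCCCCC/C=C/C=C/CCCCCC#C[Zn]Cl | intermediate
10 | (2R)-5-oxooxolane-2-carbonyl chloride | ClC(=O)[C@H]1CCC(=O)O1 | intermediate
11 | (5R)-5-[(9E,11E)-icosa-9,11-dien-2-ynoyl]oxolan-2-one | CCCCCCCC/C=C/C=C/CCCCCC#CC(=O)[C@H]1CCC(=O)O1 | intermediate
12 | (5R)-5-[(9E,11E)-3-(morpholin-4-yl)icosa-2,9,11-trienoyl]oxolan-2-one (C2=C3 geometry not defined) | CCCCCCCC/C=C/C=C/CCCCCC(=CC(=O)[C@H]1CCC(=O)O1)N1CCOCC1 | intermediate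
13 | (5R)-5-[(9E,11E)-3-oxoicosa-9,11-dienoyl]oxolan-2-one | CCCCCCCC/C=C/C=C/CCCCCC(=O)CC(=O)[C@H]1CCC(=O)O1 | intermediate
14 | potassium enolate of 13 (diketonate) | [K+].CCCCCCCC/C=C/C=C/CCCCCC(=O)C=C([O-])[C@H]1CCC(=O)O1 | intermediate
15 | potassium (4R)-2-[(7E,9E)-octadeca-7,9-dienoyl]-3-oxo-7-oxabicyclo[2.2.1]heptan-1-olate (C1 fixed by the bridge, C2 not defined) | [K+].[O-]C12CC[C@@H](O1)C(=O)C2C(=O)CCCCC/C=C/C=C/CCCCCCCC | intermediate
16 | potassium enolate of 17 (triketonate) | [K+].CCCCCCCC/C=C/C=C/CCCCCC(=O)C1=C([O-])CC[C@@H](O)C1=O | intermediate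
17 | (6R)-3,6-dihydroxy-2-[(7E,9E)-octadeca-7,9-dienoyl]cyclohex-2-en-1-one (CNP0169831.1) | CCCCCCCC/C=C/C=C/CCCCCC(=O)C1=C(O)CC[C@@H](O)C1=O | target

**Step count and risks**

Total steps: 5. Longest linear sequence: 5 (steps 1 to 5, from nona-1,8-diyne); acid 7 enters at step 3.

Steps most likely to fail:

1. Step 5 (Proposed new method). The diketonate may not reach the lactone carbonyl through the strained bridged transition state, so that intermolecular Claisen condensation or slow base-mediated erosion of C6 takes over. Fallback with known chemistry, from 13 back to 17: the lactone of 13 would be opened with K2CO3 in MeOH at 0 °C to methyl (4R,13E,15E)-4-hydroxy-5,7-dioxotetracosa-13,15-dienoate F1. F1 would be silylated without purification (TESCl, imidazole, DMF) to methyl (4R,13E,15E)-5,7-dioxo-4-[(triethylsilyl)oxy]tetracosa-13,15-dienoate F2. An ordinary open-chain 6-exo-trig Dieckmann condensation (KOtBu, THF) would give (6R)-3-hydroxy-2-[(7E,9E)-octadeca-7,9-dienoyl]-6-[(triethylsilyl)oxy]cyclohex-2-en-1-one F3, and HF·pyridine would release 17.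

2. Step 3. Configuration at C6 may be lost at the α-acyloxy acyl chloride or ynone stage (enolisation or ketene formation), or the acyl–palladium species may decarbonylate. Fallback, from 6 back to 11, replacing acyl substitution by 1,2-addition and oxidation: commercial (5R)-5-(hydroxymethyl)oxolan-2-one F4 would be oxidised (Dess–Martin periodinane, CH2Cl2) to (2R)-5-oxooxolane-2-carbaldehyde F5. Lithium acetylide 8 would add to the aldehyde at −78 °C, much faster than to the lactone, to give (5R)-5-[(9E,11E)-1-hydroxyicosa-9,11-dien-2-yn-1-yl]oxolan-2-one F6 as a mixture of carbinol epimers, and MnO2 would oxidise F6 to 11.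

3. Step 4. The amine may epimerise C6 or open the activated lactone before conjugate addition is complete, or hydrolysis of the enaminone may stall. Fallback, from 6 back to 13, bypassing the ynone and the amine: Markovnikov hydration of the terminal alkyne of 6 (Ph3PAuNTf2 cat., aq. MeOH) would give (8E,10E)-nonadeca-8,10-dien-2-one F7. Deprotonation of F7 with LiN(SiMe3)2 (2 equiv, THF, −78 °C) and Claisen-type C-acylation of the kinetic enolate with acid chloride 10 would give 13.

**Further compounds**

F1 | step 5 | methyl (4R,13E,15E)-4-hydroxy-5,7-dioxotetracosa-13,15-dienoate | CCCCCCCC/C=C/C=C/CCCCCC(=O)CC(=O)[C@H](O)CCC(=O)OC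
F2 | step 5 | methyl (4R,13E,15E)-5,7-dioxo-4-[(triethylsilyl)oxy]tetracosa-13,15-dienoate | CCCCCCCC/C=C/C=C/CCCCCC(=O)CC(=O)[C@H](O[Si](CC)(CC)CC)CCC(=O)OC
F3 | step 5 | (6R)-3-hydroxy-2-[(7E,9E)-octadeca-7,9-dienoyl]-6-[(triethylsilyl)oxy]cyclohex-2-en-1-one | CCCCCCCC/C=C/C=C/CCCCCC(=O)C1=C(O)CC[C@@H](O[Si](CC)(CC)CC)C1=O
F4 | step 3 | (5R)-5-(hydroxymethyl)oxolan-2-one | OC[C@H]1CCC(=O)O1
F5 | step 3 | (2R)-5-oxooxolane-2-carbaldehyde | O=C[C@H]1CCC(=O)O1
F6 | step 3 | (5R)-5-[(9E,11E)-1-hydroxyicosa-9,11-dien-2-yn-1-yl]oxolan-2-one | CCCCCCCC/C=C/C=C/CCCCCC#CC(O)[C@H]1CCC(=O)O1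
F7 | step 4 | (8E,10E)-nonadeca-8,10-dien-2-one | CCCCCCCC/C=C/C=C/CCCCCC(C)=O
A1 | direct plan | (5E,7E)-1-bromohexadeca-5,7-diene | BrCCCC/C=C/C=C/CCCCCCCC
A2 | direct plan | (10E,12E)-henicosa-10,12-diene-2,4-dione | CC(=O)CC(=O)CCCCC/C=C/C=C/CCCCCCCC
A3 | direct plan | methyl (2R)-oxirane-2-carboxylate | COC(=O)[C@H]1CO1
A4 | direct plan | methyl (2R,13E,15E)-2-hydroxy-5,7-dioxotetracosa-13,15-dienoate | COC(=O)[C@H](O)CCC(=O)CC(=O)CCCCC/C=C/C=C/CCCCCCCC
A5 | direct plan | (6R)-6-[(tert-butyldimethylsilyl)oxy]-3-hydroxy-2-[(7E,9E)-octadeca-7,9-dienoyl]cyclohex-2-en-1-one | CCCCCCCC/C=C/C=C/CCCCCC(=O)C1=C(O)CC[C@@H](O[Si](C)(C)C(C)(C)C)C1=O
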